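Watch the clock.

| setting | cedar | alder | maple | flask |
|---|---|---|---|---|
| left-handed substrate | 0.050 M | 0.050 M | 0.025 M | 0.050 M |
| right-handed substrate | 0.050 M | 0.050 M | 0.025 M | 0.050 M |
| partner | 2.5 equiv | 2.5 equiv | 2.5 equiv | 2.50 equiv |
| free catalyst | 15 mol% | 15 mol% | 15 mol% | 15 mol% |
| racemization catalyst | 0.2 mol% | 0.2 mol% | 0.2 mol% | 0.2 mol% |
| impurity | 0.080 mM | 0.18 mM | 0.12 mM | 0.12 mM |
| added ligand | 0.11 mM | 0.11 mM | 0.11 mM | 0.11 mM |
| remark | run made earlier | run made earlier | run made earlier |  |
| time |  |  |  | 2.5 min |

| run | time / min | left-handed product / % | right-handed product / % |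
|---|---|---|---|
| cedar | 0.417 | 13.6 | 5.8 |
| cedar | 0.833 | 22.1 | 10.3 |
| cedar | 1.33 | 28.2 | 13.3 |
| cedar | 1.50 | 31.4 | 15.2 |
| cedar | 2.00 | 35.2 | 18.0 |
| cedar | 2.50 | 37.2 | 20.7 |
| cedar | 3.00 | 39.9 | 23.6 |
| alder | 0.250 | 9.0 | 3.0 |
| alder | 0.333 | 10.7 | 4.8 |
| alder | 0.500 | 14.7 | 6.0 |
| alder | 0.833 | 21.5 | 10.5 |
| alder | 1.33 | 28.6 | 15.3 |
| alder | 2.00 | 34.3 | 17.8 |
| alder | 3.00 | 40.1 | 23.7 |
| maple | 0.667 | 6.6 | 3.2 |
| maple | 1.33 | 11.0 | 4.6 |
| maple | 2.00 | 14.8 | 6.7 |
| maple | 2.50 | 17.1 | 7.2 |
| maple | 3.00 | 19.5 | 8.7 |

(scatter of a reading: 0.5 percentage points)

- free catalyst is single-handed; left-handed substrate and right-handed substrate are mirror images of each other, charged as a racemate, each of them at the stated concentration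
- an excess is the difference of the two amounts in percent of their sum
- an excess is below zero if the other one leads

1. left-handed product and right-handed product together, in percent of the left-handed substrate and right-handed substrate charged together, at 2.5 min
2. excess of left-handed product over right-handed product in the product at 2.5 min
3. whether the exchange between left-handed substrate and right-handed substrate keeps pace with the reaction: how far the product's excess at 2.5 min gets from its value without exchange to its value with instant exchange (above 80 % keeps pace, below 20 % hardly takes part, else lags behind)

1. The flask holds a racemate, and in cedar the single-handed free catalyst turned the left-handed substrate into product faster. The readings count both substrates together, so I doubled them to get the part of each substrate used. Cedar's excess fell from 40.2 % at 0.417 min to 25.7 % at 3.00 min, so do not move the sampling time.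

2. I carried one number: the selectivity factor s, the logarithm of what remains of the left-handed substrate over that of what remains of the right-handed substrate. Cedar's last reading gave 2.50.

3. Exchange refills the left-handed substrate from the right-handed one, which pulls s down as a run proceeds. Cedar's first reading gave 2.57, and the last readings of alder and maple gave 2.52 and 2.59. I saw no fall beyond the scatter, with c(impurity) at 0.080 mM in cedar and 0.18 mM in alder. So I expected exchange to hardly take part in the flask.

4. The flask's charges match cedar's except c(impurity), which lies between cedar's and alder's. From cedar's 37.2 % left-handed product at 2.50 min, s gave 21.0 % right-handed product. That made 58.2 % in total and an excess of 27.9 %, against 42.9 % with instant exchange.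

5. The forecast gave 58.4 %, 28.5 % and "hardly takes part", calling it “plain kinetic resolution with fixed selectivity”, with an excess a little above mine.

6. The flask gave 58.4 % and 28.3 %, and exchange hardly takes part, covering 0.13 % of the way.

    left-handed substrate + racemization catalyst ⇌ right-handed substrate + racemization catalyst, rate k1*[racemization catalyst]*[left-handed substrate] forward; the back reaction follows from the equilibrium constant (k = 200 M⁻¹ s⁻¹)
    partner + free catalyst + left-handed substrate → free catalyst + left-handed product (k = 14.0 M⁻² s⁻¹)
    racemization catalyst + added ligand ⇌ idle complex, settled at all times (K = 6.50 × 10⁷ M⁻¹)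
    racemization catalyst + impurity → spent catalyst (k = 19000 M⁻¹ s⁻¹)
    partner + free catalyst + right-handed substrate → free catalyst + right-handed product (k = 5.50 M⁻² s⁻¹)

At 2.50 min the flask's left-handed substrate went to left-handed product 870 times as fast as it crossed to right-handed substrate, counting the forward exchange step alone. At that moment 0.0402 % of the racemization catalyst stood free, beside 79.6 % as idle complex and 20.4 % as spent catalyst.

With 9 mol% of free catalyst, the neighbouring flask reached 30.2 % left-handed product, and s gave 15.4 % right-handed product and an excess of 32.5 %. It computed to 15.2 % and 32.9 %.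

The data were computed for an exercise.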